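A direct plan would condense acetophenone A1 with aldehyde A2 (Claisen–Schmidt), close ring C with iodine in DMSO to give tetra-O-benzyl flavone A3, free the chelated 5-hydroxyl to give 5-hydroxyflavone A4, iodinate C6 to give iodoflavone A5, attach alkenol A6 by a Heck reaction to give styrenyl carbinol A7, and finish by hydrogenation and hydrogenolysis. Its weakest steps would be:
- The iodination of the finished flavone: it would have to tell C6 from C8 on ring A by substrate bias alone, so the position of the side chain would rest on a late selectivity.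
- The selective 5-O-debenzylation within four benzyl ethers: a protecting-group stretch that would build no bond and only prepare that iodination.
- The Heck coupling at an iodide flanked by two oxygen substituents, followed by hydrogenation of a tertiary allylic alcohol: a late pair in which the side-chain C–O bond could be lost by ionisation or hydrogenolysis.

**Retrosynthetic overview**
- Ring A (C4a, C5, C6, C7, C8, C8a) would be built last, around its side chain, by an anionic Claisen–Dieckmann [4+2] benzannulation that forms C8–C7 and C6–C5. The partners are a ring C 4-pyranone ester (its 2-methyl is C8, its ester carbon is C5) and 6,6-dimethyl-δ-valerolactone.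
- The lactone carbonyl becomes C7–OH, its α-carbon becomes C6, and the rest of its ring unfolds as the 3-hydroxy-3-methylbutyl chain; the acylation itself sets the tertiary hydroxyl free.
- Ring order: ring B is bought, ring C is made from an aroylketene and an enamino ester, ring A closes last.
- The side chain can sit only at C6, by connectivity and not by selectivity. There is no halogenation, no Heck reaction and no alkene to hydrogenate; ring A phenols and the tertiary alcohol are never protected, and only two ring B benzyl ethers remain to be removed.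

Key step: step 4

**Route**

Step 1
Reactants: 1 ethyl 5-oxohexanoate
Product: 3 6,6-dimethyltetrahydro-2H-pyran-2-one, via hydroxy ester 2 (not isolated)
Conditions: MeMgBr (1.05 equiv), THF, −78 → −20 °C; cold 1 M HCl; then PPTS (5 mol %), PhMe, 60 °C
Reagents that add atoms: methylmagnesium bromide, C[Mg]Br
Why: Grignard addition that should take the ketone in preference to the ester at low temperature, followed by acid-catalysed lactonisation of hydroxy ester 2 (6-exo-trig) with loss of ethanol; the new carbinol carbon carries two methyl groups, so no stereocentre arises.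

Step 2
Reactants: 4 2,4-bis(benzyloxy)benzoic acid; 5 2,2-dimethyl-1,3-dioxane-4,6-dione (Meldrum's acid)
Product: 6 5-{[2,4-bis(benzyloxy)phenyl](hydroxy)methylidene}-2,2-dimethyl-1,3-dioxane-4,6-dione (enol form of the aroyl Meldrum's acid)
Conditions: DCC (1.1 equiv), DMAP (1.5 equiv), CH2Cl2, 0 → 25 °C; cold aq KHSO4 wash
Reagents that add atoms: none
Why: Carbodiimide/DMAP (Steglich-type) C-acylation of the acidic methylene of Meldrum's acid through the acylpyridinium ion, the product being held as its hydrogen-bonded enol while the benzyl ethers stay untouched; no stereocentre.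

Step 3
Reactants: 6 aroyl Meldrum's acid; 7 ethyl (E)-3-(pyrrolidin-1-yl)but-2-enoate
Product: 10 ethyl 6-[2,4-bis(benzyloxy)phenyl]-2-methyl-4-oxo-4H-pyran-3-carboxylate, via aroylketene 8 (not isolated), via acylated enamino ester 9 (not isolated)
Conditions: 7 (1.5 equiv), PhMe, 110 °C, slow addition of 6; then AcOH (5 equiv), 80 °C
Reagents that add atoms: none
Why: Thermal fragmentation of 6 (loss of acetone and CO2) should give aroylketene 8, which C-acylates the nucleophilic α-carbon of the tertiary enamino ester to 9, and the enol oxygen of the aryl ketone then displaces pyrrolidine by addition–elimination under mild acid (acylketene–enamine route to 4-pyranones, formally a [4+2] cycloaddition–elimination), which places the ester at C3 and the methyl at C2 by connectivity; no stereocentre.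

Step 4
Reactants: 10 pyranone ester; 3 6,6-dimethyltetrahydro-2H-pyran-2-one
Product: 13 2-[2,4-bis(benzyloxy)phenyl]-5,7-dihydroxy-6-(3-hydroxy-3-methylbutyl)-4H-chromen-4-one, via keto ester 11 (not isolated), via trione 12 (not isolated)
Conditions: LiN(SiMe3)2 (1.1 equiv), THF, −78 °C; 3 (1.2 equiv), −78 → 0 °C; LiN(iPr)2 (2.5 equiv), −78 → 0 °C; AcOH, then pH 5 phosphate buffer
Reagents that add atoms: none
Why: Proposed new method: LiN(SiMe3)2 should deprotonate the 2-methyl group of 10 (vinylogous to both the ring C carbonyl and the 3-ester), and the exocyclic carbon of this dienolate opens lactone 3 by Claisen acylation (C8–C7), the expelled tertiary alkoxide becoming the side-chain hydroxyl of 11; LiN(iPr)2 then forms the 1,3-dianion of the new ketone, whose terminal carbanion (C6) attacks the neighbouring ester in a Dieckmann condensation (C6–C5), and loss of ethoxide and enolisation of trione 12 give aromatic ring A. The closest known reaction types are the Claisen–Dieckmann assembly of naphthalene-1,3-diols from ortho-toluate anions and esters, the ester acylation of lateral anions of 2-methyl-4-pyranones, and β-keto ester 1,3-dianion chemistry; new is their one-flask union on a 4-pyranone with a lactone as the two-carbon partner. Ring A closes in a 6-(enolendo)-exo-trig mode, and the transient stereocentre at C6 of 12 is erased on aromatisation, so the product is achiral. The step needs γ- rather than α-attack of the dienolate (the α-carbon is quaternary and attack there would break the pyranone conjugation), C- rather than O-acylation in the closure (secured by the carbon dianion), and closure onto the ester rather than the ring carbonyl (attack at C4 would give a bridged bicycle). The place of the side chain is fixed by connectivity: the lactone α-carbon can only become C6, between the two new hydroxyls, so no C8 isomer can form.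

Step 5
Reactants: 13 di-O-benzyl flavone
Product: 14 2-(2,4-dihydroxyphenyl)-5,7-dihydroxy-6-(3-hydroxy-3-methylbutyl)-4H-chromen-4-one (target, achiral)
Conditions: H2 (1 atm), 10% Pd/C, EtOAc/MeOH 1:1, 25 °C; filtration through Celite, no acid
Reagents that add atoms: none
Why: Catalytic hydrogenolysis of the two aryl benzyl ethers under neutral conditions, in which the γ-pyrone double bond of ring C should stay intact at 1 atm and the tertiary alcohol, neither allylic nor benzylic and never exposed to acid, cannot be lost or cyclise onto a neighbouring phenol; no stereocentre.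

**Compound list**
1 | ethyl 5-oxohexanoate | CCOC(=O)CCCC(C)=O | starting material
2 | ethyl 5-hydroxy-5-methylhexanoate (not isolated) | CCOC(=O)CCCC(C)(C)O | intermediate
3 | 6,6-dimethyltetrahydro-2H-pyran-2-one | CC1(C)CCCC(=O)O1 | intermediate
4 | 2,4-bis(benzyloxy)benzoic acid | O=C(O)c1ccc(OCc2ccccc2)cc1OCc1ccccc1 | starting material
5 | 2,2-dimethyl-1,3-dioxane-4,6-dione (Meldrum's acid) | CC1(C)OC(=O)CC(=O)O1 | starting material
6 | 5-{[2,4-bis(benzyloxy)phenyl](hydroxy)methylidene}-2,2-dimethyl-1,3-dioxane-4,6-dione | CC1(C)OC(=O)C(=C(O)c2ccc(OCc3ccccc3)cc2OCc2ccccc2)C(=O)O1 | intermediate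
7 | ethyl (E)-3-(pyrrolidin-1-yl)but-2-enoate | CCOC(=O)/C=C(\C)N1CCCC1 | starting material
8 | 3-[2,4-bis(benzyloxy)phenyl]prop-1-ene-1,3-dione (aroylketene, not isolated) | O=C=CC(=O)c1ccc(OCc2ccccc2)cc1OCc1ccccc1 | intermediate
9 | ethyl 2-{3-[2,4-bis(benzyloxy)phenyl]-3-oxopropanoyl}-3-(pyrrolidin-1-yl)but-2-enoate (alkene geometry not fixed, not isolated) | CCOC(=O)C(C(=O)CC(=O)c1ccc(OCc2ccccc2)cc1OCc1ccccc1)=C(C)N1CCCC1 | intermediate
10 | ethyl 6-[2,4-bis(benzyloxy)phenyl]-2-methyl-4-oxo-4H-pyran-3-carboxylate | CCOC(=O)c1c(C)oc(-c2ccc(OCc3ccccc3)cc2OCc2ccccc2)cc1=O | intermediate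
11 | ethyl 6-[2,4-bis(benzyloxy)phenyl]-2-(6-hydroxy-6-methyl-2-oxoheptyl)-4-oxo-4H-pyran-3-carboxylate (not isolated) | CCOC(=O)c1c(CC(=O)CCCC(C)(C)O)oc(-c2ccc(OCc3ccccc3)cc2OCc2ccccc2)cc1=O | intermediate
12 | 2-[2,4-bis(benzyloxy)phenyl]-6-(3-hydroxy-3-methylbutyl)-4H-chromene-4,5,7(6H,8H)-trione (racemic at C6, keto tautomer of 13, not isolated) | CC(C)(O)CCC1C(=O)Cc2oc(-c3ccc(OCc4ccccc4)cc3OCc3ccccc3)cc(=O)c2C1=O | intermediate
13 | 2-[2,4-bis(benzyloxy)phenyl]-5,7-dihydroxy-6-(3-hydroxy-3-methylbutyl)-4H-chromen-4-one | CC(C)(O)CCc1c(O)cc2oc(-c3ccc(OCc4ccccc4)cc3OCc3ccccc3)cc(=O)c2c1O | intermediate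
14 | 2-(2,4-dihydroxyphenyl)-5,7-dihydroxy-6-(3-hydroxy-3-methylbutyl)-4H-chromen-4-one (achiral) | CC(C)(O)CCc1c(O)cc2oc(-c3ccc(O)cc3O)cc(=O)c2c1O | target

**Count**
Total step count: 5. Longest linear sequence: 4 (steps 2 to 5 from acid 4); the lactone branch (step 1) joins at step 4.

**Steps most likely to fail**

Step 4 (proposed new method). The ester-stabilised dienolate may only enolise the lactone or add to it reversibly, or the closure may run through the enolate oxygen (enol-lactone formation) instead of carbon. The fallback sets out from 3 and 10 and comes back at 13; it separates the two bond formations and replaces the lactone by a chelating acyl donor. Lactone 3 would be opened with MeNH(OMe)·HCl and AlMe3 to 5-hydroxy-N-methoxy-N,5-dimethylhexanamide F1, which would be silylated (Et3SiOTf, 2,6-lutidine) to N-methoxy-N,5-dimethyl-5-[(triethylsilyl)oxy]hexanamide F2. The lithium dienolate of 10 would be acylated with F2 (Weinreb ketone synthesis, whose stable tetrahedral chelate cannot revert) to ethyl 6-[2,4-bis(benzyloxy)phenyl]-2-{6-methyl-2-oxo-6-[(triethylsilyl)oxy]heptyl}-4-oxo-4H-pyran-3-carboxylate F3. This keto ester would be isolated and closed under thermodynamic control with NaH in THF (Dieckmann closure of an ortho-(2-oxoalkyl) aryl ester to a 1,3-dihydroxyarene) to 2-[2,4-bis(benzyloxy)phenyl]-5,7-dihydroxy-6-{3-methyl-3-[(triethylsilyl)oxy]butyl}-4H-chromen-4-one F4, and Bu4NF buffered with AcOH would then give 13.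

Step 3. Dimerisation of the aroylketene may outrun its capture, because the α-carbon of the push–pull enamine is only a weak nucleophile. The fallback sets out from 7 and 4 and comes back at 9; it forms the C5–C6 bond by enolate aroylation and needs no ketene. Enamino ester 7 would be C-acetylated at its α-carbon (AcCl, pyridine, CH2Cl2, 0 °C) to ethyl 2-acetyl-3-(pyrrolidin-1-yl)but-2-enoate F5, and acid 4 would be converted with oxalyl chloride and catalytic DMF into 2,4-bis(benzyloxy)benzoyl chloride F6. Kinetic deprotonation of the acetyl methyl group of the acetylated enamine with LiN(SiMe3)2 (2.2 equiv, THF, −78 °C) and Claisen-type C-aroylation of the lithium enolate with the acid chloride should give 9. This is the enaminone enolate and acid chloride route to 6-aryl-4-pyranone-3-carboxylates, and 9 would close to 10 with AcOH as in step 3.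

Step 2. C-acylation of Meldrum's acid by an electron-rich, ortho-substituted acid may be slow, with competing rearrangement to the N-acylurea and loss of the labile adduct on purification. The fallback sets out from 4 and comes back at aroylketene 8. Acid 4 would be activated with 1,1'-carbonyldiimidazole to 1-[2,4-bis(benzyloxy)benzoyl]-1H-imidazole F7, which would be treated with the lithium enolate of tert-butyl acetate (2.2 equiv, THF, −78 °C) to give tert-butyl 3-[2,4-bis(benzyloxy)phenyl]-3-oxopropanoate F8. Heating this β-keto ester with 7 in xylene at 140 °C would expel tert-butanol and generate 8 directly, which would continue to 10 as in step 3.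

**Further compounds**
F1 | step 4 | 5-hydroxy-N-methoxy-N,5-dimethylhexanamide | CON(C)C(=O)CCCC(C)(C)O
F2 | step 4 | N-methoxy-N,5-dimethyl-5-[(triethylsilyl)oxy]hexanamide | CON(C)C(=O)CCCC(C)(C)O[Si](CC)(CC)CC
F3 | step 4 | ethyl 6-[2,4-bis(benzyloxy)phenyl]-2-{6-methyl-2-oxo-6-[(triethylsilyl)oxy]heptyl}-4-oxo-4H-pyran-3-carboxylate | CCOC(=O)c1c(CC(=O)CCCC(C)(C)O[Si](CC)(CC)CC)oc(-c2ccc(OCc3ccccc3)cc2OCc2ccccc2)cc1=O
F4 | step 4 | 2-[2,4-bis(benzyloxy)phenyl]-5,7-dihydroxy-6-{3-methyl-3-[(triethylsilyl)oxy]butyl}-4H-chromen-4-one | CC[Si](CC)(CC)OC(C)(C)CCc1c(O)cc2oc(-c3ccc(OCc4ccccc4)cc3OCc3ccccc3)cc(=O)c2c1O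
F5 | step 3 | ethyl 2-acetyl-3-(pyrrolidin-1-yl)but-2-enoate (alkene geometry not fixed) | CCOC(=O)C(C(C)=O)=C(C)N1CCCC1
F6 | step 3 | 2,4-bis(benzyloxy)benzoyl chloride | O=C(Cl)c1ccc(OCc2ccccc2)cc1OCc1ccccc1
F7 | step 2 | 1-[2,4-bis(benzyloxy)benzoyl]-1H-imidazole | O=C(c1ccc(OCc2ccccc2)cc1OCc1ccccc1)n1ccnc1
F8 | step 2 | tert-butyl 3-[2,4-bis(benzyloxy)phenyl]-3-oxopropanoate | CC(C)(C)OC(=O)CC(=O)c1ccc(OCc2ccccc2)cc1OCc1ccccc1
A1 | direct plan | 1-[2,4-bis(benzyloxy)-6-hydroxyphenyl]ethan-1-one | CC(=O)c1c(O)cc(OCc2ccccc2)cc1OCc1ccccc1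
A2 | direct plan | 2,4-bis(benzyloxy)benzaldehyde | O=Cc1ccc(OCc2ccccc2)cc1OCc1ccccc1
A3 | direct plan | 5,7-bis(benzyloxy)-2-[2,4-bis(benzyloxy)phenyl]-4H-chromen-4-one | O=c1cc(-c2ccc(OCc3ccccc3)cc2OCc2ccccc2)oc2cc(OCc3ccccc3)cc(OCc3ccccc3)c12
A4 | direct plan | 7-(benzyloxy)-2-[2,4-bis(benzyloxy)phenyl]-5-hydroxy-4H-chromen-4-one | O=c1cc(-c2ccc(OCc3ccccc3)cc2OCc2ccccc2)oc2cc(OCc3ccccc3)cc(O)c12
A5 | direct plan | 7-(benzyloxy)-2-[2,4-bis(benzyloxy)phenyl]-5-hydroxy-6-iodo-4H-chromen-4-one | O=c1cc(-c2ccc(OCc3ccccc3)cc2OCc2ccccc2)oc2cc(OCc3ccccc3)c(I)c(O)c12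
A6 | direct plan | 2-methylbut-3-en-2-ol | CC(C)(O)C=C
A7 | direct plan | 7-(benzyloxy)-2-[2,4-bis(benzyloxy)phenyl]-5-hydroxy-6-[(E)-3-hydroxy-3-methylbut-1-en-1-yl]-4H-chromen-4-one | CC(C)(O)/C=C/c1c(OCc2ccccc2)cc2oc(-c3ccc(OCc4ccccc4)cc3OCc3ccccc3)cc(=O)c2c1O
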